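A direct plan would grow the trione ring from racemic cyclobutenone A1 by a thermal ketene cascade with an ynol ether, hydrolyse to the achiral trione A2, C-acetylate to racemic A3, resolve A3 on a chiral phase and bridge its (R)-enantiomer to acylchromene A4 after Mannich activation. The ketene cascade would be weakest: the vinylketene would have to be trapped bimolecularly before [1,5]-hydrogen shift or dimerisation, on a terminus without close precedent. The resolution would discard half of an advanced intermediate. The late methylene bridging would pass through an exocyclic enone prone to self-condensation, and A4 would come from a chromene annulation that gives regioisomers.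

The dearomatised ring (C1 ketone, C2 acetyl-bearing, C4 quaternary, C6 bridge-bearing) is cut at C5–C6 and C1–C2 into two lactones: an enantiopure 3,3-disubstituted pyran-2,4-dione that holds C2–C5 with the acetyl group, and a tricyclic dihydrocoumarin whose C3, C2 and C4 become C6, C1 and the methylene bridge and whose ring oxygen masks a phenol. One Claisen–Claisen cascade exchanges both lactone C–O bonds for C–C bonds, closes the carbocycle, frees the phenol and keeps every atom. Connectivity, not selectivity, places the stereocentre set by an auxiliary-controlled alkylation; no ketene cascade, resolution or late bridging of two halves remains, and the lactone oxygen also fixes the chromene regiochemistry.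

Key step: step 8

Assumption: in the alkylation of the lithiated valine enamine the lithium ligand decides which face reacts; HMPA is taken as the additive that gives the (S)-keto ester, and the complementary ligand (trimethylamine or 1,3-dioxolane) would be used if the opposite sense were found.

Geranyl stands for (2E)-3,7-dimethylocta-2,6-dien-1-yl throughout; the dearomatised ring is numbered as in the name of 23.

Step 1
Reactants: 1 ethyl 2-methyl-3-oxobutanoate; 2 L-valine tert-butyl ester
Product: 3 ethyl (2Z)-3-{[(2S)-1-tert-butoxy-3-methyl-1-oxobutan-2-yl]amino}-2-methylbut-2-enoate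
Conditions: BF3·OEt2 (cat.), toluene, reflux, Dean–Stark
Reagents that add atoms: none
Why: Acid-catalysed condensation of the primary amine with the ketone of the β-keto ester (enamine formation) should give the hydrogen-bonded (Z)-enamino ester, in which the auxiliary carries the only stereocentre.

Step 2
Reactants: 3 ethyl (2Z)-3-{[(2S)-1-tert-butoxy-3-methyl-1-oxobutan-2-yl]amino}-2-methylbut-2-enoate; 4 geranyl bromide
Product: 6 ethyl (2S)-2-geranyl-2-methyl-3-oxobutanoate, via alkylated imine 5 (not isolated)
Conditions: LiN(i-Pr)2 (1.1 equiv), toluene, −78 °C; HMPA (1 equiv); then 4, −78 to −55 °C; then 1 M aq. HCl, rt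
Reagents that add atoms: water, O
Why: Auxiliary-controlled alkylation of a chiral lithio-enamine: the lithium is held in a chelate with the valine ester carbonyl, and the allylic bromide should attack C2 by SN2 to set the quaternary stereocentre as (S), after which mild acid hydrolyses the imine and returns the auxiliary.

Step 3
Reactants: 6 ethyl (2S)-2-geranyl-2-methyl-3-oxobutanoate; 7 1-acetyl-1H-benzotriazole
Product: 8 ethyl (2S)-2-geranyl-2-methyl-3,5-dioxohexanoate
Conditions: MgBr2·OEt2 (2.5 equiv), i-Pr2NEt (3 equiv), CH2Cl2, rt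
Reagents that add atoms: none
Why: Soft enolisation of the only enolisable position, the acetyl methyl group, through the magnesium chelate and C-acylation by the acylbenzotriazole (Claisen-type ketone acylation) should give the β-diketone without strong base and without touching the quaternary centre.

Step 4
Reactants: 8 ethyl (2S)-2-geranyl-2-methyl-3,5-dioxohexanoate
Product: 10 (3S)-3-geranyl-3,6-dimethyl-2H-pyran-2,4(3H)-dione, via diketo acid 9 (not isolated)
Conditions: LiOH, THF–H2O, rt to 40 °C; 1 M HCl to pH 3 at 0 °C, extraction; then EDC·HCl, CH2Cl2, 0 °C to rt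
Reagents that add atoms: lithium hydroxide, [Li+].[OH-] (the carboxyl oxygens of 9 become equivalent, so the lactone carbonyl oxygen of 10 may stem from it)
Why: Saponification is placed after the acetylation because the β-diketone, present as its enolate, shields the ketone next to the quaternary carbon from retro-Claisen attack, and carbodiimide activation of the cold β,δ-diketo acid should then close the six-membered enol lactone (enol lactonisation, the only ring size open to an enol oxygen), which stores the acid as an activated ester.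

Step 5
Reactants: 11 phloroglucinol; 12 hexanoyl chloride
Product: 13 1-(2,4,6-trihydroxyphenyl)hexan-1-one
Conditions: AlCl3 (3 equiv), PhNO2–CH2Cl2, rt to 50 °C; aq. HCl
Reagents that add atoms: none
Why: Friedel–Crafts acylation of the symmetrical arene should stop after one acyl group because the product is deactivated and bound to aluminium.

Step 6
Reactants: 13 1-(2,4,6-trihydroxyphenyl)hexan-1-one; 14 Meldrum's acid (2,2-dimethyl-1,3-dioxane-4,6-dione); 15 formaldehyde
Product: 18 6-hexanoyl-5,7-dihydroxy-3,4-dihydro-2H-chromen-2-one, via Meldrum's acid adduct 16 (not isolated), via lactone acid 17 (not isolated)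
Conditions: 14 and 15 (as paraformaldehyde) premixed in pyridine, rt; then 13, rt to 80 °C
Reagents that add atoms: none
Why: Three-component (Yonemitsu-type) condensation: Knoevenagel condensation gives methylene Meldrum's acid, a free ring carbon of 13 adds to it, and the para hydroxyl, the most acidic one and the only one not held in the chelate with the ketone, should open the dioxanedione with loss of acetone and then of CO2, any 8-acyl isomer from closure on an ortho hydroxyl being removed here.

Step 7
Reactants: 18 6-hexanoyl-5,7-dihydroxy-3,4-dihydro-2H-chromen-2-one; 19 3-methylbut-2-enal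
Product: 21 6-hexanoyl-5-hydroxy-8,8-dimethyl-3,4-dihydro-2H,8H-pyrano[2,3-f]chromen-2-one, via quinone methide 20 (not isolated)
Conditions: ethylenediammonium diacetate (cat.), toluene, 100 °C
Reagents that add atoms: none
Why: Amine-catalysed condensation at the single free ring carbon gives quinone methide 20, which should close by oxa-6π electrocyclisation (formal [3+3] chromene annulation), and because the oxygen on the other side of that carbon is tied up in the lactone, the pyran oxygen can only be the hydroxyl next to the acyl group.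

Step 8
Reactants: 21 6-hexanoyl-5-hydroxy-8,8-dimethyl-3,4-dihydro-2H,8H-pyrano[2,3-f]chromen-2-one; 10 (3S)-3-geranyl-3,6-dimethyl-2H-pyran-2,4(3H)-dione
Product: 23 (4R)-2-acetyl-4-geranyl-6-[(8-hexanoyl-5,7-dihydroxy-2,2-dimethyl-2H-chromen-6-yl)methyl]-3,5-dihydroxy-4-methylcyclohexa-2,5-dien-1-one, via triketo lactone 22 (not isolated)
Conditions: LiN(i-Pr)2 (2.1 equiv), THF, −78 °C; then 10, −78 to 0 °C; then 40 °C; 1 M HCl work-up at 0 °C
Reagents that add atoms: none
Why: Proposed new method: the lithium enolate at C3 of lactone 21 (formed after the phenoxide) should add to the lactone carbonyl of 10, an acylated enol and its most electrophilic site, and the tetrahedral intermediate should expel the enol oxygen to give triketo lactone 22 as its β-diketonate, whose central carbon then attacks the aryl lactone carbonyl (directly or through the acylketene formed by E1cB loss of the phenoxide) and releases the phenol, the stabilised trione enolate being the thermodynamic sink. The closest known reaction types are the Claisen acylation of lactone enolates, the opening of enol lactones by carbanions (Fujimoto–Belleau reaction), the Claisen cyclisation of 3,5,7-triketo esters to acylphloroglucinols and the base-induced isomerisation of 3,3-dialkylpyran-2,4-diones to cyclohexane-1,3,5-triones; their combination into one lactone-to-carbocycle exchange is new. The only ring closed is the six-membered carbocycle, by a 6-(enolexo)-exo-trig Claisen (Dieckmann-type) closure of C2 on C1 after the intermolecular Claisen step has made C5–C6, while both lactone rings open. No stereocentre is created: the quaternary carbon of 10 is carried over unchanged and becomes C4 with the (R) configuration because connectivity alone decides that the former lactone carbonyl of 10 bonds the bridge-bearing carbon and the former ketone flank carries the acetyl group (the C3 centre of 22 is lost on enolisation). The step needs carbonyl addition to outrun proton transfer from the C6 methyl group of 10 and from the hexanoyl chain, which the enol-ester activation, the low temperature and the phenoxide (it turns the aryl ketone into a vinylogous carboxylate) should secure, and it needs C- over O-acylation in the closure, which is secured thermodynamically because an O-acyl pyranone isomer is itself an acyl donor and funnels to the trione enolate.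

Compound list
1 | ethyl 2-methyl-3-oxobutanoate | CCOC(=O)C(C)C(C)=O | starting material
2 | L-valine tert-butyl ester | CC(C)[C@H](N)C(=O)OC(C)(C)C | starting material
3 | ethyl (2Z)-3-{[(2S)-1-tert-butoxy-3-methyl-1-oxobutan-2-yl]amino}-2-methylbut-2-enoate | CCOC(=O)/C(C)=C(/C)N[C@@H](C(C)C)C(=O)OC(C)(C)C | intermediate
4 | geranyl bromide, (2E)-1-bromo-3,7-dimethylocta-2,6-diene | BrC/C=C(\C)CCC=C(C)C | starting material
5 | ethyl (2S)-3-{[(2S)-1-tert-butoxy-3-methyl-1-oxobutan-2-yl]imino}-2-geranyl-2-methylbutanoate | CCOC(=O)[C@@](C)(C/C=C(\C)CCC=C(C)C)C(C)=N[C@@H](C(C)C)C(=O)OC(C)(C)C | intermediate (not isolated)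
6 | ethyl (2S)-2-geranyl-2-methyl-3-oxobutanoate | CCOC(=O)[C@@](C)(C/C=C(\C)CCC=C(C)C)C(C)=O | intermediate
7 | 1-acetyl-1H-benzotriazole | CC(=O)n1nnc2ccccc12 | starting material
8 | ethyl (2S)-2-geranyl-2-methyl-3,5-dioxohexanoate | CCOC(=O)[C@@](C)(C/C=C(\C)CCC=C(C)C)C(=O)CC(C)=O | intermediate
9 | (2S)-2-geranyl-2-methyl-3,5-dioxohexanoic acid | OC(=O)[C@@](C)(C/C=C(\C)CCC=C(C)C)C(=O)CC(C)=O | intermediate (not isolated)
10 | (3S)-3-geranyl-3,6-dimethyl-2H-pyran-2,4(3H)-dione | CC1=CC(=O)[C@](C)(C/C=C(\C)CCC=C(C)C)C(=O)O1 | intermediate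
11 | phloroglucinol | Oc1cc(O)cc(O)c1 | starting material
12 | hexanoyl chloride | CCCCCC(=O)Cl | starting material
13 | 1-(2,4,6-trihydroxyphenyl)hexan-1-one | CCCCCC(=O)c1c(O)cc(O)cc1O | intermediate
14 | Meldrum's acid, 2,2-dimethyl-1,3-dioxane-4,6-dione | CC1(C)OC(=O)CC(=O)O1 | starting material
15 | formaldehyde (used as paraformaldehyde) | C=O | starting material
16 | 5-[(3-hexanoyl-2,4,6-trihydroxyphenyl)methyl]-2,2-dimethyl-1,3-dioxane-4,6-dione | CCCCCC(=O)c1c(O)cc(O)c(CC2C(=O)OC(C)(C)OC2=O)c1O | intermediate (not isolated)
17 | 6-hexanoyl-5,7-dihydroxy-2-oxo-3,4-dihydro-2H-chromene-3-carboxylic acid (racemic) | CCCCCC(=O)c1c(O)cc2OC(=O)C(C(=O)O)Cc2c1O | intermediate (not isolated)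
18 | 6-hexanoyl-5,7-dihydroxy-3,4-dihydro-2H-chromen-2-one | CCCCCC(=O)c1c(O)cc2OC(=O)CCc2c1O | intermediate
19 | 3-methylbut-2-enal | CC(C)=CC=O | starting material
20 | o-quinone methide, 6-hexanoyl-5-hydroxy-8-(3-methylbut-2-en-1-ylidene)-3,4-dihydro-2H-chromene-2,7(8H)-dione | CCCCCC(=O)C1=C(O)C2=C(OC(=O)CC2)C(=CC=C(C)C)C1=O | intermediate (not isolated)
21 | 6-hexanoyl-5-hydroxy-8,8-dimethyl-3,4-dihydro-2H,8H-pyrano[2,3-f]chromen-2-one | CCCCCC(=O)c1c(O)c2CCC(=O)Oc2c2C=CC(C)(C)Oc12 | intermediate
22 | 3-[(2S)-2-geranyl-2-methyl-3,5-dioxohexanoyl]-6-hexanoyl-5-hydroxy-8,8-dimethyl-3,4-dihydro-2H,8H-pyrano[2,3-f]chromen-2-one (both C3 epimers) | CC(=O)CC(=O)[C@](C)(C/C=C(\C)CCC=C(C)C)C(=O)C1Cc2c(O)c(C(=O)CCCCC)c3OC(C)(C)C=Cc3c2OC1=O | intermediate (not isolated)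
23 | (4R)-2-acetyl-4-geranyl-6-[(8-hexanoyl-5,7-dihydroxy-2,2-dimethyl-2H-chromen-6-yl)methyl]-3,5-dihydroxy-4-methylcyclohexa-2,5-dien-1-one | CCCCCC(=O)c1c(O)c(CC2=C(O)[C@@](C)(C/C=C(\C)CCC=C(C)C)C(O)=C(C(C)=O)C2=O)c(O)c2c1OC(C)(C)C=C2 | target

Total step count: 8. Longest linear sequence: 5 steps (steps 1, 2, 3, 4 and 8); the second branch (steps 5, 6, 7) joins at step 8.

Steps most likely to fail

1. Step 8. Proton transfer from the C6 methyl group of 10 or from the hexanoyl chain to the lactone enolate, or loss of that enolate by elimination to a ketene, could outrun carbonyl addition; the closure could also stall at the O-acylated pyranone. The fallback uses known reactions only, sets out from 10 and 13 and returns at 23, at the price of a late bridging. Compound 10 would be opened with LiCH2CO2t-Bu (THF, −78 °C; carbanion opening of an enol lactone) to tert-butyl (4S)-4-geranyl-4-methyl-3,5,7-trioxooctanoate F1. Base-induced Claisen cyclisation of this triketo ester (KOt-Bu, THF) would give (4R)-2-acetyl-4-geranyl-3,5-dihydroxy-4-methylcyclohexa-2,5-dien-1-one F2. Separately, 13 would be annulated with 19 (ethylenediammonium diacetate, toluene) to 1-(5,7-dihydroxy-2,2-dimethyl-2H-chromen-8-yl)hexan-1-one F3, the isomer closed on the para oxygen being removed. F2 would be converted with dimethylmethyleneiminium iodide into the Mannich base (4R)-2-acetyl-6-[(dimethylamino)methyl]-4-geranyl-3,5-dihydroxy-4-methylcyclohexa-2,5-dien-1-one F4, which on warming with F3 in MeCN would give 23 by elimination and conjugate addition of the arene.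

2. Step 6. The lactone could close through an ortho instead of the para hydroxyl, and formaldehyde could couple two molecules of 13 through a methylene group. The fallback sets out from 13 and returns at 23 through step 8. The para hydroxyl would be silylated selectively (i-Pr3SiCl, imidazole) to 1-[2,6-dihydroxy-4-(triisopropylsilyloxy)phenyl]hexan-1-one F5. Annulation with 19 can then close only on an ortho oxygen and would give 1-[7-hydroxy-2,2-dimethyl-5-(triisopropylsilyloxy)-2H-chromen-8-yl]hexan-1-one F6. The Meldrum's acid and formaldehyde annulation at the last free ring carbon, with a single hydroxyl left to lactonise, would give 10-hexanoyl-8,8-dimethyl-5-(triisopropylsilyloxy)-3,4-dihydro-2H,8H-pyrano[3,2-g]chromen-2-one F7. Bu4NF would free 10-hexanoyl-5-hydroxy-8,8-dimethyl-3,4-dihydro-2H,8H-pyrano[3,2-g]chromen-2-one F8. F8 would enter step 8 in place of 21 and give the same 23, because its lactone oxygen is released as the second phenol.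

3. Step 2. Facial selectivity in the alkylation could be poor or reversed, and N-alkylation could compete. The fallback replaces the auxiliary by an enzymatic desymmetrisation, sets out from 4 and returns at 9. Dimethyl methylmalonate would be alkylated with 4 (NaH, THF) to dimethyl 2-geranyl-2-methylmalonate F9. An esterase chosen by screening (pH 7 buffer) would distinguish the enantiotopic ester groups and give (2S)-2-geranyl-3-methoxy-2-methyl-3-oxopropanoic acid F10; the sense of the enzymatic hydrolysis would have to be confirmed at this stage. (COCl)2 would give methyl (2R)-3-chloro-2-geranyl-2-methyl-3-oxopropanoate F11, the lithium enolate of acetone would be acylated to methyl (2S)-2-geranyl-2-methyl-3,5-dioxohexanoate F12, and LiOH would lead to 9.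

Further compounds
F1 | step 8 | tert-butyl (4S)-4-geranyl-4-methyl-3,5,7-trioxooctanoate | CC(C)(C)OC(=O)CC(=O)[C@@](C)(C/C=C(\C)CCC=C(C)C)C(=O)CC(C)=O
F2 | step 8 | (4R)-2-acetyl-4-geranyl-3,5-dihydroxy-4-methylcyclohexa-2,5-dien-1-one | C1=C(O)[C@@](C)(C/C=C(\C)CCC=C(C)C)C(O)=C(C(C)=O)C1=O
F3 | step 8 | 1-(5,7-dihydroxy-2,2-dimethyl-2H-chromen-8-yl)hexan-1-one | CCCCCC(=O)c1c(O)cc(O)c2C=CC(C)(C)Oc12
F4 | step 8 | (4R)-2-acetyl-6-[(dimethylamino)methyl]-4-geranyl-3,5-dihydroxy-4-methylcyclohexa-2,5-dien-1-one | CN(C)CC1=C(O)[C@@](C)(C/C=C(\C)CCC=C(C)C)C(O)=C(C(C)=O)C1=O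
F5 | step 6 | 1-[2,6-dihydroxy-4-(triisopropylsilyloxy)phenyl]hexan-1-one | CCCCCC(=O)c1c(O)cc(O[Si](C(C)C)(C(C)C)C(C)C)cc1O
F6 | step 6 | 1-[7-hydroxy-2,2-dimethyl-5-(triisopropylsilyloxy)-2H-chromen-8-yl]hexan-1-one | CCCCCC(=O)c1c(O)cc(O[Si](C(C)C)(C(C)C)C(C)C)c2C=CC(C)(C)Oc12
F7 | step 6 | 10-hexanoyl-8,8-dimethyl-5-(triisopropylsilyloxy)-3,4-dihydro-2H,8H-pyrano[3,2-g]chromen-2-one | CCCCCC(=O)c1c2OC(=O)CCc2c(O[Si](C(C)C)(C(C)C)C(C)C)c2C=CC(C)(C)Oc12
F8 | step 6 | 10-hexanoyl-5-hydroxy-8,8-dimethyl-3,4-dihydro-2H,8H-pyrano[3,2-g]chromen-2-one | CCCCCC(=O)c1c2OC(=O)CCc2c(O)c2C=CC(C)(C)Oc12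
F9 | step 2 | dimethyl 2-geranyl-2-methylmalonate | COC(=O)C(C)(C/C=C(\C)CCC=C(C)C)C(=O)OC
F10 | step 2 | (2S)-2-geranyl-3-methoxy-2-methyl-3-oxopropanoic acid | COC(=O)[C@@](C)(C/C=C(\C)CCC=C(C)C)C(=O)O
F11 | step 2 | methyl (2R)-3-chloro-2-geranyl-2-methyl-3-oxopropanoate | COC(=O)[C@@](C)(C/C=C(\C)CCC=C(C)C)C(=O)Cl
F12 | step 2 | methyl (2S)-2-geranyl-2-methyl-3,5-dioxohexanoate | COC(=O)[C@@](C)(C/C=C(\C)CCC=C(C)C)C(=O)CC(C)=O
A1 | direct plan | rac-3-ethoxy-4-geranyl-4-methylcyclobut-2-en-1-one | CCOC1=CC(=O)C1(C)C/C=C(\C)CCC=C(C)C
A2 | direct plan | 4-geranyl-3,5-dihydroxy-4-methylcyclohexa-2,5-dien-1-one (achiral) | O=C1C=C(O)C(C)(C/C=C(\C)CCC=C(C)C)C(O)=C1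
A3 | direct plan | rac-2-acetyl-4-geranyl-3,5-dihydroxy-4-methylcyclohexa-2,5-dien-1-one | CC(=O)C1=C(O)C(C)(C/C=C(\C)CCC=C(C)C)C(O)=CC1=O
A4 | direct plan | 1-(5,7-dihydroxy-2,2-dimethyl-2H-chromen-8-yl)hexan-1-one | CCCCCC(=O)c1c(O)cc(O)c2C=CC(C)(C)Oc12
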